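**Plan** (ring numbering: C1 ketone, C2H=C3(Et), C4H–OH, oxirane C5H–O–C6, farnesyl on C6)
1. Hardest point: the core is a pseudo-symmetric 2,5-dialkylquinone derivative. Quinone epoxidation and reduction cannot tell C5=C6 from C2=C3 or C4=O from C1=O, and C4, C5 and C6 all carry oxygen on one face.
2. Cuts, in order: the oxirane bond C6–O, the ring–chain bond C6–C1′, then both C4–O and C5–O. This leads back to flat 3-ethylphenol.
3. Enabling feature: C1(=O)–C2H=C3(Et)–C4H(O)–C5H(O)–C6 is the keto tautomer of the cis-4,5-dihydrodiol of 3-ethylphenol. The ketone is meta to the ethyl-bearing carbon and the cis oxygen pair sits on the ring edge next to the ethyl group, which is the product type of an arene dioxygenase.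
4. Forward: the carbocycle is the arene ring itself, dearomatised in step 1. The chain is joined at C6, the only α′-carbon, in step 2. The oxirane closes last, by the enzyme-installed C5 oxygen onto C6, in step 3. No protecting group is used.
5. Stereochemistry: C4 and C5 come from the enzyme. C6 is relayed from C5, because an oxirane can only be cis-fused. Both E alkenes are bought with farnesyl bromide.

Key step: step 1

Assumption: 3-ethylphenol is taken to bind to toluene dioxygenase as other meta-substituted phenols and ethylbenzene do, with the alkyl group in the hydrophobic pocket; 6 is drawn as its expected C6 epimer.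

Step 1
Reactants: 1 3-ethylphenol
Product: 3 (4R,5S)-3-ethyl-4,5-dihydroxycyclohex-2-en-1-one, via enol cis-dihydrodiol 2 (not isolated)
Conditions: whole cells of E. coli expressing toluene dioxygenase (Rieske non-haem iron arene dioxygenase), air, D-glucose, phosphate buffer pH 7.2, 30 °C; EtOAc extraction
Reagents that add atoms: dioxygen O=O
Why: The Rieske oxygenase takes two electrons from NADH through its reductase and ferredoxin, binds O2 side-on at the mononuclear iron and delivers both oxygen atoms suprafacially to one arene edge, here C4–C5, giving enol 2, which tautomerises to the conjugated enone 3 (C1=O, C6H2). The closest known reaction types are the toluene-dioxygenase cis-dihydroxylation of meta-substituted phenols to 4,5-dihydroxycyclohex-2-enones and that of ethylbenzene to its (1S,2R)-cis-dihydrodiol. No ring is closed; the flat arene ring becomes the carbocycle of the target. C4 and C5 are both set by the active site: the ethyl group lies in the pocket that holds the methyl group of toluene, so the adjacent edge is attacked from the face that gives 4R,5S, the sense needed for 9. The step needs edge selectivity (C4–C5, not the hydroxyl-bearing C1–C2 edge, which would lead to a catechol) and chemoselectivity over benzylic hydroxylation; the meta hydroxyl group points away from the iron in the productive binding mode, and tautomerisation removes 2 from further dioxygenase turnover. This one operation fixes which ring carbon is the ketone, which carries the free hydroxyl group and which side will carry the oxirane, choices that a 2,5-dialkylquinone cannot make.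

Step 2
Reactants: 3 (4R,5S)-3-ethyl-4,5-dihydroxycyclohex-2-en-1-one; 4 (2E,6E)-farnesyl bromide
Product: 6 (4R,5S,6S)-3-ethyl-4,5-dihydroxy-6-[(2E,6E)-3,7,11-trimethyldodeca-2,6,10-trien-1-yl]cyclohex-2-en-1-one, via trilithium enolate 5 (not isolated)
Conditions: LDA (3.3 equiv), THF, −78 to −40 °C; 4 (1.0 equiv), DMPU, −78 to −30 °C; AcOH/THF quench at −78 °C
Reagents that add atoms: none
Why: This is kinetic α′-deprotonation of a cyclohexenone and SN2 alkylation of its cross-conjugated lithium enolate by a primary allylic bromide, run on the O-lithiated diol in the manner of a Fráter–Seebach alkylation: the C5 oxygen is an alkoxide that cannot leave, so aromatisation is blocked, the bromide reacts without allylic shift or loss of E geometry, and it should enter anti to the two lithium alkoxides (6S), a centre that step 3 erases anyway.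

Step 3
Reactants: 6 (4R,5S,6S)-3-ethyl-4,5-dihydroxy-6-[(2E,6E)-3,7,11-trimethyldodeca-2,6,10-trien-1-yl]cyclohex-2-en-1-one
Product: 9 (4R,5R,6R)-3-ethyl-6-[(2E,6E)-farnesyl]-4-hydroxy-5,6-epoxycyclohex-2-en-1-one (CID44566894), via trilithium enolate 7 (not isolated), via iodo ketone 8 (not isolated)
Conditions: LDA (3.2 equiv), THF, −78 to −30 °C; cannulated into I2 (1.2 equiv), THF, −78 °C; AcOH/THF quench at −78 °C, aq. Na2S2O3 wash
Reagents that add atoms: none
Why: Proposed new method: LDA regenerates the planar C6 enolate 7, iodine is taken up at C6 on the face away from the C4 and C5 lithium alkoxides to give the tertiary α-iodo ketone 8, and the C5 alkoxide, now anti-periplanar to C–I, closes the oxirane by 3-exo-tet displacement with inversion, so C6 (R) is dictated by C5 because the oxirane can only be cis-fused to the six-membered ring; a syn iodide cannot close and should revert by iodide attack on iodine, the C4 alkoxide is syn to the new oxirane and cannot start a Payne shift, and the enolate should outrun the three trisubstituted alkenes for iodine at −78 °C; the closest known reaction types are the ring-closing half of the Darzens condensation and the iodine quench of β-hydroxy ester dianions to glycidic esters.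

**Compound list**
1 | 3-ethylphenol | CCc1cccc(O)c1 | starting material
2 | (1S,2R)-3-ethylcyclohexa-3,5-diene-1,2,5-triol (enol cis-dihydrodiol of 1) | CCC1=CC(O)=C[C@H](O)[C@@H]1O | intermediate
3 | (4R,5S)-3-ethyl-4,5-dihydroxycyclohex-2-en-1-one | CCC1=CC(=O)C[C@H](O)[C@@H]1O | intermediate
4 | (2E,6E)-farnesyl bromide | BrC/C=C(\C)CC/C=C(\C)CCC=C(C)C | starting material
5 | trilithium salt of 3 (C4 and C5 alkoxides, C1=C6 enolate) | [Li+].[Li+].[Li+].CCC1=CC([O-])=C[C@H]([O-])[C@@H]1[O-] | intermediate
6 | (4R,5S,6S)-3-ethyl-4,5-dihydroxy-6-[(2E,6E)-3,7,11-trimethyldodeca-2,6,10-trien-1-yl]cyclohex-2-en-1-one (farnesyl trans to C5–OH) | CCC1=CC(=O)[C@@H](C/C=C(\C)CC/C=C(\C)CCC=C(C)C)[C@H](O)[C@@H]1O | intermediate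
7 | trilithium salt of 6 (C4 and C5 alkoxides, tetrasubstituted C1=C6 enolate) | [Li+].[Li+].[Li+].CCC1=CC([O-])=C(C/C=C(\C)CC/C=C(\C)CCC=C(C)C)[C@H]([O-])[C@@H]1[O-] | intermediate
8 | dilithium (4R,5R,6S)-3-ethyl-6-farnesyl-6-iodo-1-oxocyclohex-2-ene-4,5-diolate (iodine trans to C5–O) | [Li+].[Li+].CCC1=CC(=O)[C@](I)(C/C=C(\C)CC/C=C(\C)CCC=C(C)C)[C@H]([O-])[C@@H]1[O-] | intermediate
9 | (1R,5R,6R)-4-ethyl-5-hydroxy-1-[(2E,6E)-3,7,11-trimethyldodeca-2,6,10-trien-1-yl]-7-oxabicyclo[4.1.0]hept-3-en-2-one | CCC1=CC(=O)[C@]2(C/C=C(\C)CC/C=C(\C)CCC=C(C)C)O[C@@H]2[C@@H]1O | target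

Total step count: 3. Longest linear sequence: 3 (1 → 3 → 6 → 9).

**Steps most likely to fail**

Step 3 (labelled). Several processes could defeat it:
- slow removal of the tertiary C6–H next to two lithium alkoxides;
- electron transfer from the polyanion to iodine, leading to enolate coupling or glycol cleavage;
- retro-aldol opening of the C5–C6 bond before the oxirane closes.

The fallback uses known chemistry, sets out from 6 and comes back at 9. Soft enolisation with exhaustive silylation (TMSOTf, Et3N, CH2Cl2, 0 °C) would give the tris(trimethylsilyl) cross-conjugated dienol ether F1. Bromination of this silyl enol ether (NBS, THF, −78 °C), anti to the C5 silyloxy group, would give the tertiary α-bromo ketone F2. K2CO3 in MeOH at 0 °C would then free both hydroxyl groups and close the trans-bromohydrin to 9.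

Step 2. The possible failures are:
- incomplete formation or poor solubility of the trianion;
- proton exchange between product and enolate, with double alkylation;
- O-alkylation;
- dehydration to the hydroquinone on work-up.

The fallback sets out from 3, comes back at 6 and replaces the strong-base SN2 alkylation by a neutral palladium π-allyl coupling. TESOTf and Et3N (CH2Cl2, 0 °C) would give the tris(triethylsilyl) dienol ether F3. (2E,6E)-Farnesol and methyl chloroformate (pyridine) would give farnesyl methyl carbonate F4. Palladium-catalysed allylation of the silyl enol ether by the allylic carbonate (Pd2(dba)3, dppe, THF, rt; Tsuji–Trost type) should join C6 to the unsubstituted allyl terminus and give the bis(triethylsilyl) ketone F5. HF·pyridine (THF, 0 °C) would then release 6.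

Step 1. The possible failures are:
- low turnover because the phenol is toxic to the cells;
- benzylic hydroxylation of the ethyl group;
- attack at the hydroxyl-bearing edge;
- reduction of the enone by host reductases.

The fallback leaves 1 aside. Commercial 3-iodophenol takes its place, and the route is rejoined at 3. This substrate has no benzylic C–H, and its heavy substituent anchors the ring in the pocket. The same enzyme class should convert it into the iodo ketodiol F6. The C3–ethyl bond is then made afterwards by Negishi coupling of this β-iodo enone (Et2Zn, Pd(dppf)Cl2, THF, 0 °C to rt).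

**Further compounds**
F1 | step 3 | (4R,5S)-3-ethyl-6-farnesyl-1,4,5-tris(trimethylsilyloxy)cyclohexa-1(6),2-diene (route numbering) | CCC1=CC(O[Si](C)(C)C)=C(C/C=C(\C)CC/C=C(\C)CCC=C(C)C)[C@H](O[Si](C)(C)C)[C@@H]1O[Si](C)(C)C
F2 | step 3 | (4R,5R,6S)-6-bromo-3-ethyl-6-farnesyl-4,5-bis(trimethylsilyloxy)cyclohex-2-en-1-one | CCC1=CC(=O)[C@](Br)(C/C=C(\C)CC/C=C(\C)CCC=C(C)C)[C@H](O[Si](C)(C)C)[C@@H]1O[Si](C)(C)C
F3 | step 2 | (4R,5S)-3-ethyl-1,4,5-tris(triethylsilyloxy)cyclohexa-1(6),2-diene (route numbering) | CCC1=CC(O[Si](CC)(CC)CC)=C[C@H](O[Si](CC)(CC)CC)[C@@H]1O[Si](CC)(CC)CC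
F4 | step 2 | (2E,6E)-farnesyl methyl carbonate | COC(=O)OC/C=C(\C)CC/C=C(\C)CCC=C(C)C
F5 | step 2 | (4R,5S,6S)-3-ethyl-6-farnesyl-4,5-bis(triethylsilyloxy)cyclohex-2-en-1-one | CCC1=CC(=O)[C@@H](C/C=C(\C)CC/C=C(\C)CCC=C(C)C)[C@H](O[Si](CC)(CC)CC)[C@@H]1O[Si](CC)(CC)CC
F6 | step 1 | (4S,5S)-4,5-dihydroxy-3-iodocyclohex-2-en-1-one | IC1=CC(=O)C[C@H](O)[C@@H]1O
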